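**Plan**

1. Retrosynthesis: the thirteen O–methyl bonds are cut first, then the two biaryl bonds from ring C (C3, C5) to rings D and E, then the ring B–O–ring C ether on the ring C side, then ring B itself at C2–C3 and C5–C6, and last the O–CH bond joining ring A to a malonate.
2. Enabling feature: ring B is a phloroglucinol (oxygens on C2, C4, C6) whose C1, between the C2 and C6 oxygens, carries the ether oxygen to ring A. C1 therefore maps onto the central carbon of a 2-aryloxymalonate, C2 and C6 onto its ester carbonyls, and C3–C4–C5 onto dimethyl 3-oxoglutarate.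
3. Forward: ring A is the starting phenol. Its ether is made at an sp3 carbon (step 1), ring B is closed around that carbon (step 2), freed of its esters (step 3), and two of its three hydroxyls are methylated (step 4).
4. Ring C enters as 1,3,5-tribromo-2,4,6-trimethoxybenzene (step 5). One bromide forms the B–O–C ether (step 6), the other two bring in rings D and E by a double Suzuki–Miyaura coupling (step 7). Global demethylation (step 8) ends the route.
5. Stereochemistry: the target has no stereocentre and no stereogenic axis (rings D and E are symmetric about their biaryl axes), so nothing has to be controlled.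

Key step: step 2

Remark on the chemistry: ring A is the 3,5-dihydroxyphenoxy ring. Ring B is the tetraoxygenated ring (C1 bears O–ring A, C6 bears O–ring C). Ring C is the hexasubstituted ring (C1 bears O–ring B; C3 and C5 bear rings D and E). All hydroxyls are carried as methyl ethers. Dimethyl chloromalonate is used in place of the bromo compound to suppress halophilic attack by the electron-rich phenoxide.

**Route**

Step 1
Reactants: 1 3,5-dimethoxyphenol; 2 dimethyl chloromalonate
Product: 3 dimethyl 2-(3,5-dimethoxyphenoxy)malonate
Conditions: K2CO3, acetone, reflux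
Reagents that add atoms: none
Why: Williamson-type SN2 O-alkylation of the potassium phenoxide at the doubly activated secondary chloride should be fast in acetone, and the chloride rather than the bromide is chosen so that ring halogenation and C-alkylation of the electron-rich ring stay minor.

Step 2
Reactants: 3 dimethyl 2-(3,5-dimethoxyphenoxy)malonate (1.3 equiv); 4 dimethyl 3-oxoglutarate
Product: 6 dimethyl 5-(3,5-dimethoxyphenoxy)-2,4,6-trihydroxybenzene-1,3-dicarboxylate, via open-chain Claisen adduct 5 (not isolated)
Conditions: NaOMe (3.3 equiv), MeOH–toluene, 4 added slowly, reflux with removal of MeOH; then 1 M HCl, 0 °C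
Reagents that add atoms: none
Why: This is a double Claisen (C-acylation) cyclocondensation in which the sodium enolate of 4 attacks one ester carbonyl of 3 and expels methoxide to give adduct 5, whose second α-carbon then attacks the remaining malonate ester, so that the C2–C3 and C5–C6 bonds of ring B form and the cyclohexane-1,3,5-trione enolises to the aromatic triol. The closest known reaction type is the alkoxide-mediated condensation of malonic esters with acetonedicarboxylic esters to phloroglucinoldicarboxylates, together with the use of 2-aryloxymalonates as 1,3-bis-electrophiles towards 1,3-binucleophiles under NaOMe. Ring B closes by a 6-exo-trig acyl substitution, which is favoured for either enolate geometry. No stereocentre is created, since the two sp3 carbons of 5 become aromatic carbons. The step needs cross-condensation over self-condensation of 4 and C- over O-acylation in the ring closure; the first is secured by feeding 4 slowly into an excess of 3 and base, the second by the reversibility of every acylation under methoxide, which returns pyranone and retro-Claisen by-products to the pathway ending in the aromatic trisodium salt. Because the A–O–B oxygen already sits on the malonate carbon, no arylation is needed at the crowded C1 between two oxygens.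

Step 3
Reactants: 6 dimethyl 5-(3,5-dimethoxyphenoxy)-2,4,6-trihydroxybenzene-1,3-dicarboxylate
Product: 8 2-(3,5-dimethoxyphenoxy)benzene-1,3,5-triol, via ring B diacid 7 (not isolated)
Conditions: 2 M NaOH (aq), reflux, Ar; then conc. HCl to pH 1, 70 °C
Reagents that add atoms: none
Why: Saponification gives diacid 7, a β-keto acid in its keto tautomer, which should lose both carboxyl groups on acidification and mild heating (protodecarboxylation of a phloroglucinolcarboxylic acid), while the aryl methyl ethers and the diaryl ether are inert to aqueous base and dilute acid.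

Step 4
Reactants: 8 2-(3,5-dimethoxyphenoxy)benzene-1,3,5-triol
Product: 9 2-(3,5-dimethoxyphenoxy)-3,5-dimethoxyphenol
Conditions: dry HCl (about 2 M) in MeOH, 25–45 °C, stopped at the diether stage
Reagents that add atoms: methanol, CO
Why: Acid-catalysed etherification of a phloroglucinol through its keto tautomer (the reaction that converts phloroglucinol into 3,5-dimethoxyphenol) should methylate the unhindered oxygen para to the aryloxy group and one flanking oxygen, because the only other dimethyl ether would need both hindered flanking positions to react before the open one and the third etherification, next to the aryloxy-bearing carbon, is the slowest.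

Step 5
Reactants: 10 1,3,5-trimethoxybenzene
Product: 11 1,3,5-tribromo-2,4,6-trimethoxybenzene
Conditions: Br2 (3.3 equiv), CH2Cl2, 0 °C to rt
Reagents that add atoms: bromine, BrBr
Why: Threefold electrophilic aromatic bromination of a ring in which every free position is ortho or para to three methoxy groups should give the symmetric tribromide, which serves as ring C with one site for the ether and two for rings D and E.

Step 6
Reactants: 9 2-(3,5-dimethoxyphenoxy)-3,5-dimethoxyphenol; 11 1,3,5-tribromo-2,4,6-trimethoxybenzene (3 equiv)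
Product: 12 1,3-dibromo-5-[2-(3,5-dimethoxyphenoxy)-3,5-dimethoxyphenoxy]-2,4,6-trimethoxybenzene
Conditions: CuI (20 mol %), 2,2,6,6-tetramethylheptane-3,5-dione (50 mol %), Cs2CO3, NMP, 120 °C
Reagents that add atoms: none
Why: Ullmann diaryl ether synthesis with a monovalent copper catalyst is established for 2,6-dimethoxyaryl bromides and methoxylated phenols, the diketone ligand accelerates coupling of electron-rich bromides, and the threefold excess of the symmetric tribromide should hold the reaction at the mono-ether.

Step 7
Reactants: 12 1,3-dibromo-5-[2-(3,5-dimethoxyphenoxy)-3,5-dimethoxyphenoxy]-2,4,6-trimethoxybenzene; 13 2,4,6-trimethoxyphenylboronic acid (5 equiv, in portions)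
Product: 14 1-[2-(3,5-dimethoxyphenoxy)-3,5-dimethoxyphenoxy]-2,4,6-trimethoxy-3,5-bis(2,4,6-trimethoxyphenyl)benzene
Conditions: Pd(OAc)2 (10 mol %), SPhos (20 mol %), K3PO4, toluene–H2O (10:1), 100 °C
Reagents that add atoms: none
Why: In this twofold Suzuki–Miyaura coupling the bulky electron-rich biarylphosphine should support oxidative addition of zerovalent palladium into the di-ortho-methoxy C–Br bonds and reductive elimination to the tetra-ortho-oxygenated biaryls, while the excess of 13 offsets its protodeboronation.

Step 8
Reactants: 14 1-[2-(3,5-dimethoxyphenoxy)-3,5-dimethoxyphenoxy]-2,4,6-trimethoxy-3,5-bis(2,4,6-trimethoxyphenyl)benzene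
Product: 15 2-[2-(3,5-dihydroxyphenoxy)-3,5-dihydroxyphenoxy]-4,6-bis(2,4,6-trihydroxyphenyl)benzene-1,3,5-triol (CNP0228669.0)
Conditions: BBr3 (30 equiv), CH2Cl2, −78 °C to rt; then H2O, 0 °C; work-up under Ar
Reagents that add atoms: none
Why: Lewis-acid ether cleavage by BBr3 (O-complexation followed by bromide attack at methyl) should remove all thirteen methyl groups and leave the diaryl ether and biaryl bonds intact, since bromide cannot attack their sp2 carbons, and hydrolysis of the aryl borates then releases the target.

**Compound list**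

1 | 3,5-dimethoxyphenol | COc1cc(O)cc(OC)c1 | starting material
2 | dimethyl chloromalonate | COC(=O)C(Cl)C(=O)OC | starting material
3 | dimethyl 2-(3,5-dimethoxyphenoxy)malonate | COC(=O)C(Oc1cc(OC)cc(OC)c1)C(=O)OC | intermediate
4 | dimethyl 3-oxoglutarate | COC(=O)CC(=O)CC(=O)OC | starting material
5 | dimethyl 2-[2-(3,5-dimethoxyphenoxy)-3-methoxy-3-oxopropanoyl]-3-oxopentanedioate (open-chain Claisen adduct, mixture of tautomers) | COC(=O)CC(=O)C(C(=O)OC)C(=O)C(Oc1cc(OC)cc(OC)c1)C(=O)OC | intermediate (not isolated)
6 | dimethyl 5-(3,5-dimethoxyphenoxy)-2,4,6-trihydroxybenzene-1,3-dicarboxylate | COC(=O)c1c(O)c(C(=O)OC)c(O)c(Oc2cc(OC)cc(OC)c2)c1O | intermediate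
7 | 5-(3,5-dimethoxyphenoxy)-2,4,6-trihydroxybenzene-1,3-dicarboxylic acid | OC(=O)c1c(O)c(C(O)=O)c(O)c(Oc2cc(OC)cc(OC)c2)c1O | intermediate (not isolated)
8 | 2-(3,5-dimethoxyphenoxy)benzene-1,3,5-triol | COc1cc(Oc2c(O)cc(O)cc2O)cc(OC)c1 | intermediate
9 | 2-(3,5-dimethoxyphenoxy)-3,5-dimethoxyphenol | COc1cc(Oc2c(O)cc(OC)cc2OC)cc(OC)c1 | intermediate
10 | 1,3,5-trimethoxybenzene | COc1cc(OC)cc(OC)c1 | starting material
11 | 1,3,5-tribromo-2,4,6-trimethoxybenzene | COc1c(Br)c(OC)c(Br)c(OC)c1Br | intermediate
12 | 1,3-dibromo-5-[2-(3,5-dimethoxyphenoxy)-3,5-dimethoxyphenoxy]-2,4,6-trimethoxybenzene | COc1cc(Oc2c(OC)cc(OC)cc2Oc2c(OC)c(Br)c(OC)c(Br)c2OC)cc(OC)c1 | intermediate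
13 | 2,4,6-trimethoxyphenylboronic acid | COc1cc(OC)c(B(O)O)c(OC)c1 | starting material
14 | 1-[2-(3,5-dimethoxyphenoxy)-3,5-dimethoxyphenoxy]-2,4,6-trimethoxy-3,5-bis(2,4,6-trimethoxyphenyl)benzene | COc1cc(Oc2c(OC)cc(OC)cc2Oc2c(OC)c(-c3c(OC)cc(OC)cc3OC)c(OC)c(-c3c(OC)cc(OC)cc3OC)c2OC)cc(OC)c1 | intermediate
15 | 2-[2-(3,5-dihydroxyphenoxy)-3,5-dihydroxyphenoxy]-4,6-bis(2,4,6-trihydroxyphenyl)benzene-1,3,5-triol | Oc1cc(O)cc(Oc2c(O)cc(O)cc2Oc2c(O)c(-c3c(O)cc(O)cc3O)c(O)c(-c3c(O)cc(O)cc3O)c2O)c1 | target

**Step count and risks**

Total step count: 8. Longest linear sequence: 7 (steps 1, 2, 3, 4, 6, 7, 8); step 5 is a one-step side branch.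

Steps most likely to fail:

Step 4. The etherification may not stop cleanly at the diether. Methanol may also exchange at the ring A carbon that carries the diaryl ether oxygen, breaking the A–O–B link, or acid may drive cyclodehydration between rings A and B. The fallback sets out from 8 and over-protects before deprotecting selectively. Exhaustive O-methylation (dimethyl sulfate, K2CO3, acetone, reflux) should give 2-(3,5-dimethoxyphenoxy)-1,3,5-trimethoxybenzene F1. One flanking methoxy group is then removed with BCl3 (1.1 equiv, CH2Cl2, −78 to 0 °C). Boron can bridge a flanking methoxy oxygen and the neighbouring diaryl ether oxygen in a five-membered chelate, whereas the isolated methoxy groups of ring A and the para position lack this assistance. After the first cleavage the aryl borate occupies the ether oxygen and discourages a second. Aqueous work-up returns to the route at 9.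

Step 6. Oxidative addition of copper into the electron-rich, doubly ortho-substituted C–Br bond may be too slow, so that hydrodebromination, a second etherification on the same ring C, or decomposition of the phenoxide takes over. The fallback sets out from 9 and grows ring C around the oxygen without any metal-mediated C–O coupling, repeating the logic of steps 1–3:
- O-alkylation of 9 with 2 (K2CO3, acetone) should give dimethyl 2-[2-(3,5-dimethoxyphenoxy)-3,5-dimethoxyphenoxy]malonate F2.
- Condensation with 4 under NaOMe should pass through the open-chain adduct dimethyl 2-{2-[2-(3,5-dimethoxyphenoxy)-3,5-dimethoxyphenoxy]-3-methoxy-3-oxopropanoyl}-3-oxopentanedioate F3 to dimethyl 5-[2-(3,5-dimethoxyphenoxy)-3,5-dimethoxyphenoxy]-2,4,6-trihydroxybenzene-1,3-dicarboxylate F4.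
- Saponification (aqueous NaOH, then HCl and heat) leads by way of 5-[2-(3,5-dimethoxyphenoxy)-3,5-dimethoxyphenoxy]-2,4,6-trihydroxybenzene-1,3-dicarboxylic acid F5 to 2-[2-(3,5-dimethoxyphenoxy)-3,5-dimethoxyphenoxy]benzene-1,3,5-triol F6.
- Iodine with NaHCO3 in aqueous THF at 0 °C should iodinate only the free phloroglucinol ring, the methylated rings A and B being inert to it, giving 2-[2-(3,5-dimethoxyphenoxy)-3,5-dimethoxyphenoxy]-4,6-diiodobenzene-1,3,5-triol F7.
- Methylation (dimethyl sulfate, K2CO3, acetone) should give 1-[2-(3,5-dimethoxyphenoxy)-3,5-dimethoxyphenoxy]-3,5-diiodo-2,4,6-trimethoxybenzene F8.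
- Coupling of F8 with 13 under the conditions of step 7 comes back to the route at 14.

Step 7. Protodeboronation of the doubly ortho-substituted, electron-rich boronic acid may outrun transmetalation, so that the coupling stalls at the mono-arylated bromide or ends in hydrodebromination. The fallback sets out from 12 and replaces the boron nucleophile by an organozinc, which has no protodemetalation pathway under anhydrous conditions (Negishi coupling). Lithiation of 10 between two methoxy groups (n-BuLi, THF, 0 °C to rt) should give (2,4,6-trimethoxyphenyl)lithium F9. Transmetalation with ZnCl2 gives (2,4,6-trimethoxyphenyl)zinc chloride F10. This is coupled with 12 (Pd(OAc)2, SPhos, THF–NMP, 70 °C) and returns to the route at 14.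

**Further compounds**

F1 | step 4 | 2-(3,5-dimethoxyphenoxy)-1,3,5-trimethoxybenzene | COc1cc(Oc2c(OC)cc(OC)cc2OC)cc(OC)c1
F2 | step 6 | dimethyl 2-[2-(3,5-dimethoxyphenoxy)-3,5-dimethoxyphenoxy]malonate | COC(=O)C(Oc1cc(OC)cc(OC)c1Oc1cc(OC)cc(OC)c1)C(=O)OC
F3 | step 6 | dimethyl 2-{2-[2-(3,5-dimethoxyphenoxy)-3,5-dimethoxyphenoxy]-3-methoxy-3-oxopropanoyl}-3-oxopentanedioate | COC(=O)CC(=O)C(C(=O)OC)C(=O)C(Oc1cc(OC)cc(OC)c1Oc1cc(OC)cc(OC)c1)C(=O)OC
F4 | step 6 | dimethyl 5-[2-(3,5-dimethoxyphenoxy)-3,5-dimethoxyphenoxy]-2,4,6-trihydroxybenzene-1,3-dicarboxylate | COC(=O)c1c(O)c(C(=O)OC)c(O)c(Oc2cc(OC)cc(OC)c2Oc2cc(OC)cc(OC)c2)c1O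
F5 | step 6 | 5-[2-(3,5-dimethoxyphenoxy)-3,5-dimethoxyphenoxy]-2,4,6-trihydroxybenzene-1,3-dicarboxylic acid | OC(=O)c1c(O)c(C(O)=O)c(O)c(Oc2cc(OC)cc(OC)c2Oc2cc(OC)cc(OC)c2)c1O
F6 | step 6 | 2-[2-(3,5-dimethoxyphenoxy)-3,5-dimethoxyphenoxy]benzene-1,3,5-triol | Oc1cc(O)c(Oc2cc(OC)cc(OC)c2Oc2cc(OC)cc(OC)c2)c(O)c1
F7 | step 6 | 2-[2-(3,5-dimethoxyphenoxy)-3,5-dimethoxyphenoxy]-4,6-diiodobenzene-1,3,5-triol | Oc1c(I)c(O)c(Oc2cc(OC)cc(OC)c2Oc2cc(OC)cc(OC)c2)c(O)c1I
F8 | step 6 | 1-[2-(3,5-dimethoxyphenoxy)-3,5-dimethoxyphenoxy]-3,5-diiodo-2,4,6-trimethoxybenzene | COc1c(I)c(OC)c(Oc2cc(OC)cc(OC)c2Oc2cc(OC)cc(OC)c2)c(OC)c1I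
F9 | step 7 | (2,4,6-trimethoxyphenyl)lithium | [Li]c1c(OC)cc(OC)cc1OC
F10 | step 7 | (2,4,6-trimethoxyphenyl)zinc chloride | Cl[Zn]c1c(OC)cc(OC)cc1OC
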